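**Assumptions:** the SMILES is read as the (2S)-flavan; (−)-sparteine, 9-BBN, iPrOBpin and N,N-diisopropylcarbamoyl chloride (CbCl) are bought reagents. Abbreviations: prenyl = 3-methylbut-2-en-1-yl; allyl = prop-2-en-1-yl; Cb = N,N-diisopropylcarbamoyl; pin = pinacolato; TES = triethylsilyl.

## Retrosynthetic overview

1. Target ⇐ triacetate (methanolysis) ⇐ allyl→prenyl cross-metathesis ⇐ one-pot triple aromatic Claisen rearrangement (two O-allyl on ring B, one O-prenyl on ring A) of a (2S)-flavan tri-ether.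
2. Pyran ring C ⇐ Mitsunobu O1–C2 closure (inversion) of an (R)-1,3-diarylpropan-1-ol.
3. Key C2–C1' bond: C2 is used as a nucleophile, as the (S)-α-lithiated primary carbamate (a chiral α-oxygenated carbanion), and joined to the ring B aryl–boron carbon by a 1,2-metalate shift; this sets C2 in the bond-forming step.
4. Ring B boronate ⇐ 4-bromocatechol (2 steps); ring A carbamate ⇐ 4-bromoresorcinol + hydroborated allyl carbamate (B-alkyl Suzuki).
5. Ring order: rings A and B are bought; ring C is the only ring formed (step 8); the three C-isoprenyl groups are placed after ring closure.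

## Route

Step 1
Reactants: 1 4-bromocatechol (4-bromobenzene-1,2-diol); 2 allyl bromide
Product: 3 4-bromo-1,2-bis(allyloxy)benzene
Conditions: 2 (2.4 equiv in all), K2CO3 (3 equiv), DMF, 60 °C, N2
Reagents that add atoms: allyl bromide (second equivalent), C=CCBr
Why: Double Williamson O-allylation of the catechol consumes two equivalents of allyl bromide, one per hydroxyl, and the allyl ethers serve both as catechol protection and as the later Claisen precursors.

Step 2
Reactants: 3 4-bromo-1,2-bis(allyloxy)benzene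
Product: 5 2-[3,4-bis(allyloxy)phenyl]-4,4,5,5-tetramethyl-1,3,2-dioxaborolane, via aryllithium 4 (not isolated)
Conditions: n-BuLi, THF, −78 °C; iPrOBpin, −78 °C → rt; H2O
Reagents that add atoms: 2-isopropoxy-4,4,5,5-tetramethyl-1,3,2-dioxaborolane, CC(C)OB1OC(C)(C)C(C)(C)O1
Why: Bromine–lithium exchange is much faster at −78 °C than any reaction of the allyl ethers, and the aryllithium is trapped by the borate (borylation).

Step 3
Reactants: 6 4-bromoresorcinol (4-bromobenzene-1,3-diol); 7 prenyl bromide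
Product: 8 2-bromo-5-(prenyloxy)phenol
Conditions: K2CO3 (1.0 equiv), 7 (1.0 equiv), acetone, rt
Reagents that add atoms: none
Why: Williamson mono-alkylation goes mainly at the unhindered hydroxyl para to bromine, because the ortho-bromo phenoxide is less nucleophilic and shielded; the minor regioisomer and bis-ether are removed by chromatography.

Step 4
Reactants: 9 allyl alcohol
Product: 10 allyl N,N-diisopropylcarbamate
Conditions: CbCl, Et3N, CH2Cl2, reflux
Reagents that add atoms: N,N-diisopropylcarbamoyl chloride, CC(C)N(C(C)C)C(Cl)=O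
Why: O-carbamoylation of the primary alcohol installs the group that later directs lithiation and acts as leaving group.

Step 5
Reactants: 10 allyl N,N-diisopropylcarbamate; 8 2-bromo-5-(prenyloxy)phenol
Product: 12 3-[2-hydroxy-4-(prenyloxy)phenyl]propyl N,N-diisopropylcarbamate, via alkylborane 11 (not isolated)
Conditions: 9-BBN (1.25 equiv), 10 (1.3 equiv), THF, 0 °C → rt; then 8, PdCl2(dppf) (5 mol %), aq K3PO4, DMF, 60 °C
Reagents that add atoms: none
Why: Anti-Markovnikov hydroboration followed by B-alkyl Suzuki–Miyaura coupling at the aryl bromide; all B–H is consumed before 8 is added, so its prenyl alkene is untouched.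

Step 6
Reactants: 12 3-[2-hydroxy-4-(prenyloxy)phenyl]propyl N,N-diisopropylcarbamate
Product: 13 3-[4-(prenyloxy)-2-(triethylsilyloxy)phenyl]propyl N,N-diisopropylcarbamate
Conditions: TESCl, imidazole, CH2Cl2, 0 °C → rt
Reagents that add atoms: chlorotriethylsilane, CC[Si](Cl)(CC)CC
Why: Silylation masks the acidic phenol for the organolithium step with a group that the later basic peroxide work-up removes without a separate step.

Step 7
Reactants: 13 3-[4-(prenyloxy)-2-(triethylsilyloxy)phenyl]propyl N,N-diisopropylcarbamate; 5 2-[3,4-bis(allyloxy)phenyl]-4,4,5,5-tetramethyl-1,3,2-dioxaborolane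
Product: 17 2-{(3R)-3-[3,4-bis(allyloxy)phenyl]-3-hydroxypropyl}-5-(prenyloxy)phenol, via lithiated carbamate 14 (not isolated), via boronate complex 15 (not isolated), via secondary boronic ester 16 (not isolated)
Conditions: s-BuLi (1.2 equiv), (−)-sparteine (1.2 equiv), Et2O, −78 °C, 5 h; 5 (1.3 equiv), −78 °C, 1 h, then 40 °C, 6 h; then NaOH (2 M), H2O2 (30%), THF, 0 °C → rt
Reagents that add atoms: hydrogen peroxide, OO
Why: Hoppe–Aggarwal lithiation–borylation: (−)-sparteine-directed removal of the pro-S α-proton gives a configurationally stable (S)-α-oxygenated carbanion (C2 as a nucleophile) that adds to the aryl boronate with retention, the aryl group then shifts 1,2 from boron to carbon with inversion as the carbamate leaves, and C–B oxidation with retention gives the (R)-carbinol, so C2 is set in the C–C bond-forming event while the basic peroxide also cleaves the aryl triethylsilyl ether.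

Step 8
Reactants: 17 2-{(3R)-3-[3,4-bis(allyloxy)phenyl]-3-hydroxypropyl}-5-(prenyloxy)phenol
Product: 18 (2S)-2-[3,4-bis(allyloxy)phenyl]-7-(prenyloxy)-3,4-dihydro-2H-chromene
Conditions: PPh3, DIAD, toluene (0.02 M), −20 °C → rt
Reagents that add atoms: none
Why: Intramolecular Mitsunobu etherification: the only free phenol displaces the activated (R)-carbinol in a 6-exo SN2 closure with inversion to give the (2S) pyran ring, run cold, dilute and in a non-polar solvent to suppress ionisation of the alkoxy-substituted benzylic centre.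

Step 9
Reactants: 18 (2S)-2-[3,4-bis(allyloxy)phenyl]-7-(prenyloxy)-3,4-dihydro-2H-chromene
Product: 19 (2S)-2-(3,4-diacetoxy-2,5-diallylphenyl)-6-(2-methylbut-3-en-2-yl)-3,4-dihydro-2H-chromen-7-yl acetate
Conditions: Ac2O (10 equiv), PhNEt2, 200 °C (sealed tube), 16 h; then Ac2O, DMAP, pyridine, rt
Reagents that add atoms: acetic anhydride, CC(=O)OC(C)=O
Why: Three aromatic Claisen rearrangements in one operation, each to the only or the less hindered ortho position (3'-O-allyl → C2', 4'-O-allyl → C5', 7-O-prenyl → C6 with allyl inversion to the 1,1-dimethylallyl group, para to the ring oxygen as in other 2-alkoxy-4-prenyloxy arenes), with each phenol acetylated as it is unmasked (no single intermediate accumulates) so that no free 4'-hydroxyl can open the pyran ring through a quinone methide and racemise C2.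

Step 10
Reactants: 19 (2S)-2-(3,4-diacetoxy-2,5-diallylphenyl)-6-(2-methylbut-3-en-2-yl)-3,4-dihydro-2H-chromen-7-yl acetate; 20 2-methylbut-2-ene
Product: 21 (2S)-2-[3,4-diacetoxy-2,5-bis(3-methylbut-2-en-1-yl)phenyl]-6-(2-methylbut-3-en-2-yl)-3,4-dihydro-2H-chromen-7-yl acetate
Conditions: second-generation Grubbs catalyst RuCl2(=CHPh)(H2IMes)(PCy3) (5 mol %), 1,4-benzoquinone (10 mol %), 20/CH2Cl2 1:1, 40 °C (sealed)
Reagents that add atoms: none
Why: Olefin cross-metathesis turns the two unhindered allyl groups into prenyl groups, while the vinyl group on the quaternary carbon is too hindered to enter the catalytic cycle and benzoquinone suppresses allyl-to-propenyl isomerisation.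

Step 11
Reactants: 21 (2S)-2-[3,4-diacetoxy-2,5-bis(3-methylbut-2-en-1-yl)phenyl]-6-(2-methylbut-3-en-2-yl)-3,4-dihydro-2H-chromen-7-yl acetate
Product: 22 (2S)-2-[3,4-dihydroxy-2,5-bis(3-methylbut-2-en-1-yl)phenyl]-6-(2-methylbut-3-en-2-yl)-3,4-dihydro-2H-chromen-7-ol (CNP0118330.1)
Conditions: K2CO3 (0.3 equiv), degassed MeOH/THF, Ar, 0 °C → rt; AcOH quench
Reagents that add atoms: none
Why: Base-catalysed transesterification removes the three aryl acetates under cold, oxygen-free, acid-free conditions that spare the catechol, the prenyl groups and the C2 stereocentre.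

## Compound list

1 | 4-bromobenzene-1,2-diol (4-bromocatechol) | Oc1ccc(Br)cc1O | starting material
2 | allyl bromide (3-bromoprop-1-ene) | C=CCBr | starting material
3 | 4-bromo-1,2-bis(allyloxy)benzene | C=CCOc1ccc(Br)cc1OCC=C | intermediate
4 | [3,4-bis(allyloxy)phenyl]lithium | [Li]c1ccc(OCC=C)c(OCC=C)c1 | intermediate (not isolated)
5 | 2-[3,4-bis(allyloxy)phenyl]-4,4,5,5-tetramethyl-1,3,2-dioxaborolane | C=CCOc1ccc(B2OC(C)(C)C(C)(C)O2)cc1OCC=C | intermediate
6 | 4-bromobenzene-1,3-diol (4-bromoresorcinol) | Oc1ccc(Br)c(O)c1 | starting material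
7 | prenyl bromide (1-bromo-3-methylbut-2-ene) | CC(C)=CCBr | starting material
8 | 2-bromo-5-[(3-methylbut-2-en-1-yl)oxy]phenol | CC(C)=CCOc1ccc(Br)c(O)c1 | intermediate
9 | allyl alcohol (prop-2-en-1-ol) | C=CCO | starting material
10 | allyl N,N-diisopropylcarbamate | C=CCOC(=O)N(C(C)C)C(C)C | intermediate
11 | 3-(9-borabicyclo[3.3.1]nonan-9-yl)propyl N,N-diisopropylcarbamate | CC(C)N(C(C)C)C(=O)OCCCB1C2CCCC1CCC2 | intermediate (not isolated)
12 | 3-{2-hydroxy-4-[(3-methylbut-2-en-1-yl)oxy]phenyl}propyl N,N-diisopropylcarbamate | CC(C)=CCOc1ccc(CCCOC(=O)N(C(C)C)C(C)C)c(O)c1 | intermediate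
13 | 3-{4-[(3-methylbut-2-en-1-yl)oxy]-2-(triethylsilyloxy)phenyl}propyl N,N-diisopropylcarbamate | CC(C)=CCOc1ccc(CCCOC(=O)N(C(C)C)C(C)C)c(O[Si](CC)(CC)CC)c1 | intermediate
14 | (1S)-1-lithio-3-{4-(prenyloxy)-2-(triethylsilyloxy)phenyl}propyl N,N-diisopropylcarbamate (sparteine complex) | [Li][C@H](OC(=O)N(C(C)C)C(C)C)CCc1ccc(OCC=C(C)C)cc1O[Si](CC)(CC)CC | intermediate (not isolated)
15 | lithium [3,4-bis(allyloxy)phenyl][(1S)-1-(diisopropylcarbamoyloxy)-3-{4-(prenyloxy)-2-(triethylsilyloxy)phenyl}propyl](pinacolato)borate | [Li+].CC(C)N(C(C)C)C(=O)O[C@H](CCc1ccc(OCC=C(C)C)cc1O[Si](CC)(CC)CC)[B-]1(c2ccc(OCC=C)c(OCC=C)c2)OC(C)(C)C(C)(C)O1 | intermediate (not isolated)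
16 | 2-[(1R)-1-[3,4-bis(allyloxy)phenyl]-3-{4-(prenyloxy)-2-(triethylsilyloxy)phenyl}propyl]-4,4,5,5-tetramethyl-1,3,2-dioxaborolane | CC1(C)OB(OC1(C)C)[C@H](CCc1ccc(OCC=C(C)C)cc1O[Si](CC)(CC)CC)c1ccc(OCC=C)c(OCC=C)c1 | intermediate (not isolated)
17 | 2-{(3R)-3-[3,4-bis(allyloxy)phenyl]-3-hydroxypropyl}-5-[(3-methylbut-2-en-1-yl)oxy]phenol | O[C@H](CCc1ccc(OCC=C(C)C)cc1O)c1ccc(OCC=C)c(OCC=C)c1 | intermediate
18 | (2S)-2-[3,4-bis(allyloxy)phenyl]-7-[(3-methylbut-2-en-1-yl)oxy]-3,4-dihydro-2H-chromene | C=CCOc1ccc([C@@H]2CCc3ccc(OCC=C(C)C)cc3O2)cc1OCC=C | intermediate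
19 | (2S)-2-(3,4-diacetoxy-2,5-diallylphenyl)-6-(2-methylbut-3-en-2-yl)-3,4-dihydro-2H-chromen-7-yl acetate | C=CCc1cc([C@@H]2CCc3cc(C(C)(C)C=C)c(OC(C)=O)cc3O2)c(CC=C)c(OC(C)=O)c1OC(C)=O | intermediate
20 | 2-methylbut-2-ene | CC=C(C)C | starting material
21 | (2S)-2-[3,4-diacetoxy-2,5-bis(3-methylbut-2-en-1-yl)phenyl]-6-(2-methylbut-3-en-2-yl)-3,4-dihydro-2H-chromen-7-yl acetate | CC(C)=CCc1cc([C@@H]2CCc3cc(C(C)(C)C=C)c(OC(C)=O)cc3O2)c(CC=C(C)C)c(OC(C)=O)c1OC(C)=O | intermediate
22 | (2S)-2-[3,4-dihydroxy-2,5-bis(3-methylbut-2-en-1-yl)phenyl]-6-(2-methylbut-3-en-2-yl)-3,4-dihydro-2H-chromen-7-ol (CNP0118330.1) | C=CC(C)(C)c1cc2c(cc1O)O[C@H](c1cc(CC=C(C)C)c(O)c(O)c1CC=C(C)C)CC2 | target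

## Step count and risk

Total steps: 11. Longest linear sequence: 8 steps (steps 3, 5, 6, 7, 8, 9, 10, 11); the ring B branch is steps 1 and 2, and step 4 supplies the carbamate for step 5.

**Step 7 (lithiation–borylation).** Risks are competing deprotonation next to the prenyl ether oxygen, a sluggish 1,2-shift, and an er below about 95:5. Fallback: it sets out from 13 (with 3 as the aryl source) and comes back at 17; the carbanion is first stored as an isolable boron compound and the aryl group is brought in as the organolithium. Compound 13 is lithiated as in step 7 and quenched with iPrOBpin to give the α-carbamoyloxy boronic ester (1S)-1-(4,4,5,5-tetramethyl-1,3,2-dioxaborolan-2-yl)-3-{4-(prenyloxy)-2-(triethylsilyloxy)phenyl}propyl N,N-diisopropylcarbamate F1, which can be purified and its er measured. Aryllithium 4 (from 3 and n-BuLi, THF, −78 °C) is added to F1 to form the same boronate complex 15. This rearranges on warming (MgBr2·OEt2 if needed) to 16 and is oxidised with NaOH/H2O2 to 17.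

**Step 8 (Mitsunobu closure).** Risk is partial ionisation of the 3,4-dialkoxybenzylic oxyphosphonium, giving racemisation or elimination to the 1,3-diarylpropene. Fallback: it sets out from 13 and 5 and comes back at 18; the ring is closed at the aryl carbon with retention, so the benzylic carbon is never substituted. Step 7 run with (+)-sparteine gives the enantiomeric alcohol 2-{(3S)-3-[3,4-bis(allyloxy)phenyl]-3-hydroxypropyl}-5-(prenyloxy)phenol F2. PhNTf2/K2CO3 converts only the phenol into the aryl triflate 2-{(3S)-3-[3,4-bis(allyloxy)phenyl]-3-hydroxypropyl}-5-(prenyloxy)phenyl trifluoromethanesulfonate F3. Intramolecular C–O coupling (Pd(OAc)2, 2-(di-tert-butylphosphino)-1,1'-binaphthyl, Cs2CO3, toluene, 70 °C) forms the O1–C8a bond and gives 18. Allyl aryl ethers are normally carried through zerovalent-palladium couplings when no soft allyl scavenger is present.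

**Step 9 (triple Claisen rearrangement).** Risks are migration of the 3'-O-allyl group to C6' instead of the crowded C2', some C8 product on ring A, and loss of isoprene from the prenyl ether. Fallback: it sets out from 3 and comes back at 22, and makes the ring B C-allyl groups before the fragments are joined. Heating 3 in PhNEt2 at 200 °C gives the catechol 3,6-diallyl-4-bromobenzene-1,2-diol F4, where each allyl group has a single open ortho position. TBSOTf/2,6-lutidine gives the bis(silyl ether) 3,6-diallyl-4-bromo-1,2-bis(tert-butyldimethylsilyloxy)benzene F5. Cross-metathesis with 20 (second-generation Grubbs catalyst RuCl2(=CHPh)(H2IMes)(PCy3)) gives the diprenyl bromide 4-bromo-1,2-bis(tert-butyldimethylsilyloxy)-3,6-bis(3-methylbut-2-en-1-yl)benzene F6. n-BuLi then iPrOBpin gives the boronic ester 2-[3,4-bis(tert-butyldimethylsilyloxy)-2,5-bis(3-methylbut-2-en-1-yl)phenyl]-4,4,5,5-tetramethyl-1,3,2-dioxaborolane F7. Coupling F7 with 13 under the step 7 conditions gives the alcohol 2-{(3R)-3-[3,4-bis(tert-butyldimethylsilyloxy)-2,5-diprenylphenyl]-3-hydroxypropyl}-5-(prenyloxy)phenol F8; the flanked silyl ethers survive the peroxide work-up. The Mitsunobu closure of step 8 gives the flavan (2S)-2-[3,4-bis(tert-butyldimethylsilyloxy)-2,5-diprenylphenyl]-7-(prenyloxy)-3,4-dihydro-2H-chromene F9. A single Claisen rearrangement (PhNEt2, 190 °C; no trap is needed because the 4'-oxygen is silylated) gives the phenol (2S)-2-[3,4-bis(tert-butyldimethylsilyloxy)-2,5-diprenylphenyl]-6-(2-methylbut-3-en-2-yl)-3,4-dihydro-2H-chromen-7-ol F10. Tetrabutylammonium fluoride buffered with AcOH in THF at 0 °C then gives 22.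

## Further compounds

F1 | step 7 | (1S)-1-(4,4,5,5-tetramethyl-1,3,2-dioxaborolan-2-yl)-3-{4-(prenyloxy)-2-(triethylsilyloxy)phenyl}propyl N,N-diisopropylcarbamate | CC(C)N(C(C)C)C(=O)O[C@H](CCc1ccc(OCC=C(C)C)cc1O[Si](CC)(CC)CC)B1OC(C)(C)C(C)(C)O1
F2 | step 8 | 2-{(3S)-3-[3,4-bis(allyloxy)phenyl]-3-hydroxypropyl}-5-(prenyloxy)phenol | O[C@@H](CCc1ccc(OCC=C(C)C)cc1O)c1ccc(OCC=C)c(OCC=C)c1
F3 | step 8 | 2-{(3S)-3-[3,4-bis(allyloxy)phenyl]-3-hydroxypropyl}-5-(prenyloxy)phenyl trifluoromethanesulfonate | O[C@@H](CCc1ccc(OCC=C(C)C)cc1OS(=O)(=O)C(F)(F)F)c1ccc(OCC=C)c(OCC=C)c1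
F4 | step 9 | 3,6-diallyl-4-bromobenzene-1,2-diol | Oc1c(O)c(CC=C)c(Br)cc1CC=C
F5 | step 9 | 3,6-diallyl-4-bromo-1,2-bis(tert-butyldimethylsilyloxy)benzene | C=CCc1cc(Br)c(CC=C)c(O[Si](C)(C)C(C)(C)C)c1O[Si](C)(C)C(C)(C)C
F6 | step 9 | 4-bromo-1,2-bis(tert-butyldimethylsilyloxy)-3,6-bis(3-methylbut-2-en-1-yl)benzene | CC(C)=CCc1cc(Br)c(CC=C(C)C)c(O[Si](C)(C)C(C)(C)C)c1O[Si](C)(C)C(C)(C)C
F7 | step 9 | 2-[3,4-bis(tert-butyldimethylsilyloxy)-2,5-bis(3-methylbut-2-en-1-yl)phenyl]-4,4,5,5-tetramethyl-1,3,2-dioxaborolane | CC(C)=CCc1cc(B2OC(C)(C)C(C)(C)O2)c(CC=C(C)C)c(O[Si](C)(C)C(C)(C)C)c1O[Si](C)(C)C(C)(C)C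
F8 | step 9 | 2-{(3R)-3-[3,4-bis(tert-butyldimethylsilyloxy)-2,5-bis(3-methylbut-2-en-1-yl)phenyl]-3-hydroxypropyl}-5-(prenyloxy)phenol | O[C@H](CCc1ccc(OCC=C(C)C)cc1O)c1cc(CC=C(C)C)c(O[Si](C)(C)C(C)(C)C)c(O[Si](C)(C)C(C)(C)C)c1CC=C(C)C
F9 | step 9 | (2S)-2-[3,4-bis(tert-butyldimethylsilyloxy)-2,5-bis(3-methylbut-2-en-1-yl)phenyl]-7-(prenyloxy)-3,4-dihydro-2H-chromene | CC(C)=CCOc1ccc2c(c1)O[C@H](c1cc(CC=C(C)C)c(O[Si](C)(C)C(C)(C)C)c(O[Si](C)(C)C(C)(C)C)c1CC=C(C)C)CC2
F10 | step 9 | (2S)-2-[3,4-bis(tert-butyldimethylsilyloxy)-2,5-bis(3-methylbut-2-en-1-yl)phenyl]-6-(2-methylbut-3-en-2-yl)-3,4-dihydro-2H-chromen-7-ol | C=CC(C)(C)c1cc2c(cc1O)O[C@H](c1cc(CC=C(C)C)c(O[Si](C)(C)C(C)(C)C)c(O[Si](C)(C)C(C)(C)C)c1CC=C(C)C)CC2
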